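All runs come from a simulation from invented constants; scatter was added.

A small charge of free catalyst turned a racemate of substrates with partner, and the earlier runs read the two substrates but no product.

common to all: left-handed substrate 0.14 M; right-handed substrate 0.14 M; partner 0.168 M; free catalyst 0.28 mM

| charge | added ligand | remark | time |
|---|---|---|---|
| ash | 0.085 mM | run made earlier |  |
| birch | 0.34 mM | run made earlier |  |
| flask | 0.17 mM |  | 10 d |

- ash (time / d: left-handed substrate / %, right-handed substrate / %): 2.50: 28, 43; 5.00: 26, 41; 8.00: 20, 39; 10.0: 22, 34
- birch (time / d: left-handed substrate / %, right-handed substrate / %): 1.25: 37, 47; 4.00: 28, 41; 6.00: 26, 38; 10.0: 22, 39

(readings scatter by 1.5 percentage points)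

- part of the left-handed substrate and right-handed substrate charged together that has reacted at 10 d
- excess of left-handed product over right-handed product in the product at 10 d
- excess of right-handed substrate over left-handed substrate among what is left of the two at 10 d

- free catalyst is single-handed; left-handed substrate and right-handed substrate are mirror images of each other, charged as a racemate, each of them at the stated concentration
- an excess is the difference of the two amounts in percent of their sum
- an excess is below zero if the other one leads

I carried one quantity, the owed excess: the product excess that the loss of the two substrates pays for. The substrates were charged equally, so their gap is the lead one product gains if each product keeps its hand: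

owed excess = [c(right-handed substrate) − c(left-handed substrate)] / part reacted

The added ligand of the flask, 0.17 mM, lay between that of ash, 0.085 mM, and that of birch, 0.34 mM. I therefore took the mean of their readings at 10 d:

part reacted = 41.5 %
gap = 15 percentage points
owed excess = 34.9 %

Two extreme versions bound eP. If each product keeps its hand, eP equals the owed excess. If the products scramble as they form, eP vanishes while the substrates read the same. Mirror-image products have equal energy, so any passage between them shrinks the excess, and the flask must lie between these versions. The runs read no product, so I committed to the owed excess as an upper estimate of eP, an estimate that carries the scatter of its readings.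

The forecast gave c 41.5 %, eP 40 % and eS 28 %, resting on “a selectivity of about 3 in both runs”, the selectivity factor. My upper estimate stood lower than its eP.

The flask gave c 44.1 %, eP 10.0 % and eS 27.7 %.

    left-handed product ⇌ right-handed product (k = 0.00361 /h)
    2 free catalyst → spent catalyst (k = 19.2 /M/h)
    partner + free catalyst + right-handed substrate → free catalyst + right-handed product (k = 130 /M²/h)
    partner + free catalyst + left-handed substrate → free catalyst + left-handed product (k = 350 /M²/h)
    free catalyst + added ligand ⇌ idle complex, settled at all times (K = 3900 /M)

The two products pass into each other with a relaxation half-life, by that step alone and both ways together, of 4.00 d, shorter than the 10 d run. The eP of the flask came to 28.7 % of the 34.9 % that I had estimated as owed. The rule also reads eS × (1 − c) / c, so the neighbour charged with 0.42 M of partner, at c 78.9 % and eS 70.1 %, owed 18.7 %, and its product showed 2.26 %.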